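## Retrosynthetic overview

- The p‑coumarate is attached last, at the C6 hydroxyl of the diol, with the phenol masked as acetate. The trans C5/C6 pair comes from hydroboration of a C5=C6 alkene. The C5 carbinol side chain is built from a C5 enol silane (triflate, methoxycarbonylation, MeMgBr).
- Key disconnection: the seven‑membered ring at C3a–C4 and C8–C8a. A cyclopropylzinc reagent (C6–C7–C8 as a three‑membered ring bearing the C8 methyl and, on C6, a 2‑silyloxyvinyl group holding C5 and C4) is coupled with (3S)‑3‑methylcyclopent‑1‑enyl triflate. The cis‑1,2‑dialkenylcyclopropane so formed undergoes Cope rearrangement in the same flask.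
- Enabling feature: in the seven‑membered ring the tetrasubstituted C8=C8a alkene (exocyclic to the five‑membered ring) and the functionalised C5–C6 pair are separated only by the C7 methylene. The ring is therefore a masked cyclohepta‑1,4‑diene, the retron of a divinylcyclopropane rearrangement in which the cyclopentene supplies one alkene.
- Ring order: the five‑membered ring is bought (3‑methylcyclopent‑2‑enone; C3 by asymmetric conjugate reduction). A temporary cyclopropane follows (both centres from one carbinol by directed Simmons–Smith reaction). The seven‑membered ring comes last, by ring expansion of the cyclopropane, which also sets C3a by chirality transfer.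

Key step: step 7

Remark: ring positions are numbered as in azulene (C3 carries the ring methyl, C3a is the ring‑fusion CH, C4–C8 are the seven‑membered ring carbons, C8a is the sp2 ring‑fusion carbon).
Remark: the ligand antipodes named in steps 1 and 6 are those assumed, from the usual sense of induction of these catalyst families, to give the drawn configurations; the mirror‑image ligand would be used if the sense proved opposite.

## Route

Step 1
Reactants: 1 pent-3-yn-2-one
Product: 2 (2S)-pent-3-yn-2-ol
Conditions: RuCl[(S,S)-TsDPEN](p-cymene) (0.5 mol%), KOH (1 mol%), i-PrOH, 25 °C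
Reagents that add atoms: none
Why: Noyori-type asymmetric transfer hydrogenation of an alkynyl ketone; the chiral Ru hydride differentiates the alkynyl and methyl flanks and should set the (S)-carbinol, from which both cyclopropane centres are later derived.

Step 2
Reactants: 2 (2S)-pent-3-yn-2-ol
Product: 4 (2S,3Z)-4-iodopent-3-en-2-ol, via cyclic alkenylalanate 3 (not isolated)
Conditions: NaAlH2(OCH2CH2OCH3)2 (1.5 equiv), THF, 0 °C → rt; then I2, THF, −78 °C
Reagents that add atoms: iodine, SMILES II
Why: Hydroxyl-directed trans-hydroalumination of a propargylic alcohol places aluminium on the distal alkyne carbon in the five-membered alanate 3, and iodinolysis of the C–Al bond with retention should give the Z-iodoalkene with iodine cis to the carbinol carbon.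

Step 3
Reactants: 4 (2S,3Z)-4-iodopent-3-en-2-ol
Product: 5 (1S)-1-[(1R,2R)-2-iodo-2-methylcyclopropyl]ethan-1-ol
Conditions: Et2Zn (2.2 equiv), CH2I2 (4.4 equiv), CH2Cl2, −10 → 0 °C
Reagents that add atoms: diiodomethane, SMILES ICI
Why: Hydroxyl-directed Simmons–Smith cyclopropanation; allylic 1,3-strain with the cis iodine holds the carbinol hydrogen in the alkene plane, the zinc alkoxide delivers methylene to the face syn to oxygen, and the stereospecific addition keeps iodine cis to the side chain, so the (S)-carbinol should give the (1R,2R) ring.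

Step 4
Reactants: 5 (1S)-1-[(1R,2R)-2-iodo-2-methylcyclopropyl]ethan-1-ol
Product: 6 1-[(1R,2R)-2-iodo-2-methylcyclopropyl]ethan-1-one
Conditions: Dess–Martin periodinane, NaHCO3, CH2Cl2, 0 °C → rt
Reagents that add atoms: none
Why: Dess–Martin oxidation of a secondary alcohol under buffered conditions that do not enolise the ketone toward the ring, so the cis cyclopropane should survive.

Step 5
Reactants: 6 1-[(1R,2R)-2-iodo-2-methylcyclopropyl]ethan-1-one
Product: 7 tert-butyl({1-[(1R,2R)-2-iodo-2-methylcyclopropyl]ethenyl}oxy)dimethylsilane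
Conditions: t-BuMe2SiOTf, Et3N, CH2Cl2, 0 °C
Reagents that add atoms: tert-butyldimethylsilyl trifluoromethanesulfonate, SMILES CC(C)(C)[Si](C)(C)OS(=O)(=O)C(F)(F)F
Why: Soft enolisation and O-silylation; only the methyl side can enolise (an enol toward the ring would be an alkylidenecyclopropane), which gives the 2-silyloxyvinyl group that serves as the second alkene of the rearrangement.

Step 6
Reactants: 8 3-methylcyclopent-2-en-1-one
Product: 11 (3S)-3-methylcyclopent-1-en-1-yl trifluoromethanesulfonate, via bis(enoxy)diphenylsilane 9 (not isolated), via lithium enolate 10 (not isolated)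
Conditions: CuCl (3 mol%), NaOt-Bu (3 mol%), (S)-p-Tol-BINAP (3 mol%), Ph2SiH2 (0.52 equiv), toluene, 0 °C; then MeLi (1.0 equiv), THF, 0 °C; then PhNTf2, −78 → 0 °C
Reagents that add atoms: N-phenylbis(trifluoromethanesulfonimide), SMILES O=S(=O)(N(c1ccccc1)S(=O)(=O)C(F)(F)F)C(F)(F)F
Why: Copper hydride asymmetric conjugate reduction sets C3 and gives a regiodefined enol silane; MeLi frees the lithium enolate without proton transfer, and O-triflation with PhNTf2 fixes the C1=C2 enol regiochemistry.

Step 7
Reactants: 7 tert-butyl({1-[(1R,2R)-2-iodo-2-methylcyclopropyl]ethenyl}oxy)dimethylsilane; 11 (3S)-3-methylcyclopent-1-en-1-yl trifluoromethanesulfonate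
Product: 15 tert-butyl{[(3S,3aS)-3,8-dimethyl-1,2,3,3a,4,7-hexahydroazulen-5-yl]oxy}dimethylsilane, via cyclopropyllithium 12 (not isolated), via cyclopropylzinc chloride 13 (not isolated), via cis-1,2-dialkenylcyclopropane 14 (not isolated)
Conditions: t-BuLi (2.1 equiv), Et2O, −78 °C; ZnCl2 (1.2 equiv), THF, −78 → 0 °C; then 11, Pd2(dba)3 (2.5 mol%), SPhos (10 mol%), THF, 25 → 65 °C
Reagents that add atoms: none
Why: Iodine–lithium exchange with retention gives 12, ZnCl2 converts it into the configurationally stable zinc reagent 13, and Negishi coupling with 11 at the cyclopropyl carbon forms the C8–C8a bond with retention to give the cis-1,2-dialkenylcyclopropane 14, which on warming undergoes a Cope ([3,3]) shift that forms the C3a–C4 bond, cleaves the C6–C8 cyclopropane bond and leaves the tetrasubstituted C8=C8a alkene and the C5=C6 enol silane. The closest known reaction types are the palladium-catalysed coupling of cyclopropylzinc halides with alkenyl triflates and the cis-divinylcyclopropane to cyclohepta-1,4-diene rearrangement used for seven-membered ring annulation onto cycloalkenyl units. The seven-membered ring is closed by sigmatropic ring expansion of the three-membered ring through the boat transition state in which both alkenes lie over the cyclopropane, not by an ionic or radical closure. The only new stereocentre, C3a, is set by chirality transfer: for the (1S,2R) cyclopropane only one boat geometry exists, and it delivers the vinyl terminus C4 to the cyclopentene face syn to the C3 methyl group, against the steric preference of the ring. The step needs retention at C8 through lithium, zinc and palladium (cyclopropyl metals do not invert at these temperatures), the cis relation of the two alkenyl groups (fixed by the Z-iodoalkene of step 2 and the stereospecific cyclopropanation), and alkene termini without inward-pointing substituents (a ring CH and a CH2) so that the rearrangement outruns one-centre epimerisation of the cyclopropane.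

Step 8
Reactants: 15 tert-butyl{[(3S,3aS)-3,8-dimethyl-1,2,3,3a,4,7-hexahydroazulen-5-yl]oxy}dimethylsilane
Product: 17 (3S,3aS)-3,8-dimethyl-1,2,3,3a,4,7-hexahydroazulen-5-yl trifluoromethanesulfonate, via caesium enolate 16 (not isolated)
Conditions: CsF, PhNTf2, DME, rt
Reagents that add atoms: N-phenylbis(trifluoromethanesulfonimide), SMILES O=S(=O)(N(c1ccccc1)S(=O)(=O)C(F)(F)F)C(F)(F)F
Why: Fluoride cleaves the O–Si bond to the caesium enolate whose regiochemistry was fixed by the rearrangement, and O-triflation by PhNTf2 in the same flask traps it before proton transfer can move the double bond.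

Step 9
Reactants: 17 (3S,3aS)-3,8-dimethyl-1,2,3,3a,4,7-hexahydroazulen-5-yl trifluoromethanesulfonate
Product: 18 methyl (3S,3aS)-3,8-dimethyl-1,2,3,3a,4,7-hexahydroazulene-5-carboxylate
Conditions: Pd(OAc)2 (5 mol%), PPh3 (10 mol%), CO (1 atm), Et3N, MeOH/DMF, 60 °C
Reagents that add atoms: carbon monoxide, SMILES [C-]#[O+]; methanol, SMILES CO
Why: Palladium-catalysed methoxycarbonylation of an alkenyl triflate (oxidative addition to zerovalent palladium, CO insertion, methanolysis), which should leave the isolated alkenes untouched.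

Step 10
Reactants: 18 methyl (3S,3aS)-3,8-dimethyl-1,2,3,3a,4,7-hexahydroazulene-5-carboxylate
Product: 19 2-[(3S,3aS)-3,8-dimethyl-1,2,3,3a,4,7-hexahydroazulen-5-yl]propan-2-ol
Conditions: MeMgBr (3 equiv), THF, −40 → 0 °C
Reagents that add atoms: methylmagnesium bromide, SMILES C[Mg]Br
Why: Double Grignard addition to the ester gives the tertiary carbinol; at low temperature carbonyl addition should outrun deprotonation at the doubly allylic C7.

Step 11
Reactants: 19 2-[(3S,3aS)-3,8-dimethyl-1,2,3,3a,4,7-hexahydroazulen-5-yl]propan-2-ol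
Product: 21 (3S,3aS,5S,6S)-5-(2-hydroxypropan-2-yl)-3,8-dimethyl-1,2,3,3a,4,5,6,7-octahydroazulen-6-ol, via cyclic alkoxyborane 20 (not isolated)
Conditions: BH3·THF (2.2 equiv), THF, 0 °C → rt; then NaOH, H2O2, 0 °C
Reagents that add atoms: hydrogen peroxide, SMILES OO
Why: Hydroboration–oxidation: boron adds to the less substituted C6 of the trisubstituted alkene, syn addition of H and B makes the C5 side chain and the C6 hydroxyl trans, and attack on the ring face anti to the C3a–C3 bond (the face of H-3a) should set both centres as (5S,6S), while the tetrasubstituted alkene is too hindered to react at 0 °C.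

Step 12
Reactants: 21 (3S,3aS,5S,6S)-5-(2-hydroxypropan-2-yl)-3,8-dimethyl-1,2,3,3a,4,5,6,7-octahydroazulen-6-ol; 22 (2E)-3-[4-(acetyloxy)phenyl]prop-2-enoic acid
Product: 24 (3S,3aS,5S,6S)-5-(2-hydroxypropan-2-yl)-3,8-dimethyl-1,2,3,3a,4,5,6,7-octahydroazulen-6-yl (2E)-3-[4-(acetyloxy)phenyl]prop-2-enoate, via mixed anhydride 23 (not isolated)
Conditions: 22, 2,4,6-Cl3C6H2COCl, Et3N, toluene, rt; then 21, DMAP, toluene, rt → 40 °C
Reagents that add atoms: none
Why: Yamaguchi esterification through the mixed anhydride 23; DMAP transfers the cinnamoyl group to the secondary C6 hydroxyl while the tertiary hydroxyl stays free.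

Step 13
Reactants: 24 (3S,3aS,5S,6S)-5-(2-hydroxypropan-2-yl)-3,8-dimethyl-1,2,3,3a,4,5,6,7-octahydroazulen-6-yl (2E)-3-[4-(acetyloxy)phenyl]prop-2-enoate
Product: 25 (3S,3aS,5S,6S)-5-(2-hydroxypropan-2-yl)-3,8-dimethyl-1,2,3,3a,4,5,6,7-octahydroazulen-6-yl (2E)-3-(4-hydroxyphenyl)prop-2-enoate
Conditions: K2CO3 (0.2 equiv), MeOH, 0 °C
Reagents that add atoms: none
Why: Base-catalysed transesterification; the aryl acetate, with a phenoxide leaving group, is methanolysed far faster than the hindered secondary cinnamate, which frees the phenol and gives the target.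

## Compound list

1 | pent-3-yn-2-one | CC#CC(C)=O | starting material
2 | (2S)-pent-3-yn-2-ol | C[C@H](O)C#CC | intermediate
3 | sodium (5S)-2,2-bis(2-methoxyethoxy)-3,5-dimethyl-2,5-dihydro-1,2-oxaaluminol-2-uide (cyclic alkenylalanate) | C[C@@H]1O[Al-](OCCOC)(OCCOC)C(C)=C1.[Na+] | intermediate (not isolated)
4 | (2S,3Z)-4-iodopent-3-en-2-ol | C[C@H](O)/C=C(I)/C | intermediate
5 | (1S)-1-[(1R,2R)-2-iodo-2-methylcyclopropyl]ethan-1-ol | C[C@H](O)[C@H]1C[C@@]1(C)I | intermediate
6 | 1-[(1R,2R)-2-iodo-2-methylcyclopropyl]ethan-1-one | CC(=O)[C@H]1C[C@@]1(C)I | intermediate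
7 | tert-butyl({1-[(1R,2R)-2-iodo-2-methylcyclopropyl]ethenyl}oxy)dimethylsilane | C=C(O[Si](C)(C)C(C)(C)C)[C@H]1C[C@@]1(C)I | intermediate
8 | 3-methylcyclopent-2-en-1-one | CC1=CC(=O)CC1 | starting material
9 | bis{[(3S)-3-methylcyclopent-1-en-1-yl]oxy}diphenylsilane | c1ccccc1[Si](OC2=C[C@@H](C)CC2)(OC3=C[C@@H](C)CC3)c4ccccc4 | intermediate (not isolated)
10 | lithium (3S)-3-methylcyclopent-1-en-1-olate | [Li+].[O-]C1=C[C@@H](C)CC1 | intermediate (not isolated)
11 | (3S)-3-methylcyclopent-1-en-1-yl trifluoromethanesulfonate | O=S(=O)(OC1=C[C@@H](C)CC1)C(F)(F)F | intermediate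
12 | {(1S,2S)-2-[1-(tert-butyldimethylsilyloxy)ethenyl]-1-methylcyclopropyl}lithium | C=C(O[Si](C)(C)C(C)(C)C)[C@H]1C[C@@]1(C)[Li] | intermediate (not isolated)
13 | chloro{(1R,2R)-2-[1-(tert-butyldimethylsilyloxy)ethenyl]-1-methylcyclopropyl}zinc | C=C(O[Si](C)(C)C(C)(C)C)[C@H]1C[C@@]1(C)[Zn]Cl | intermediate (not isolated)
14 | tert-butyldimethyl[(1-{(1S,2R)-2-methyl-2-[(3S)-3-methylcyclopent-1-en-1-yl]cyclopropyl}ethenyl)oxy]silane | C=C(O[Si](C)(C)C(C)(C)C)[C@H]1C[C@@]1(C)C2=C[C@@H](C)CC2 | intermediate (not isolated)
15 | tert-butyl{[(3S,3aS)-3,8-dimethyl-1,2,3,3a,4,7-hexahydroazulen-5-yl]oxy}dimethylsilane | CC1=C2CC[C@H](C)[C@@H]2CC(O[Si](C)(C)C(C)(C)C)=CC1 | intermediate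
16 | caesium (3S,3aS)-3,8-dimethyl-1,2,3,3a,4,7-hexahydroazulen-5-olate | CC1=C2CC[C@H](C)[C@@H]2CC([O-])=CC1.[Cs+] | intermediate (not isolated)
17 | (3S,3aS)-3,8-dimethyl-1,2,3,3a,4,7-hexahydroazulen-5-yl trifluoromethanesulfonate | CC1=C2CC[C@H](C)[C@@H]2CC(OS(=O)(=O)C(F)(F)F)=CC1 | intermediate
18 | methyl (3S,3aS)-3,8-dimethyl-1,2,3,3a,4,7-hexahydroazulene-5-carboxylate | CC1=C2CC[C@H](C)[C@@H]2CC(C(=O)OC)=CC1 | intermediate
19 | 2-[(3S,3aS)-3,8-dimethyl-1,2,3,3a,4,7-hexahydroazulen-5-yl]propan-2-ol | CC1=C2CC[C@H](C)[C@@H]2CC(C(C)(C)O)=CC1 | intermediate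
20 | cyclic alkoxyborane: 1,2-oxaborolane (B–H) joining the carbinol oxygen and C6, with (3S,3aS,5S,6S) configuration at the azulene positions | CC1=C2CC[C@H](C)[C@@H]2C[C@H]3[C@H](C1)[BH]OC3(C)C | intermediate (not isolated)
21 | (3S,3aS,5S,6S)-5-(2-hydroxypropan-2-yl)-3,8-dimethyl-1,2,3,3a,4,5,6,7-octahydroazulen-6-ol | CC1=C2CC[C@H](C)[C@@H]2C[C@H](C(C)(C)O)[C@@H](O)C1 | intermediate
22 | (2E)-3-[4-(acetyloxy)phenyl]prop-2-enoic acid | CC(=O)Oc1ccc(/C=C/C(=O)O)cc1 | starting material
23 | (2E)-3-[4-(acetyloxy)phenyl]prop-2-enoic 2,4,6-trichlorobenzoic anhydride | CC(=O)Oc1ccc(/C=C/C(=O)OC(=O)c2c(Cl)cc(Cl)cc2Cl)cc1 | intermediate (not isolated)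
24 | (3S,3aS,5S,6S)-5-(2-hydroxypropan-2-yl)-3,8-dimethyl-1,2,3,3a,4,5,6,7-octahydroazulen-6-yl (2E)-3-[4-(acetyloxy)phenyl]prop-2-enoate | CC1=C2CC[C@H](C)[C@@H]2C[C@H](C(C)(C)O)[C@@H](OC(=O)/C=C/c2ccc(OC(C)=O)cc2)C1 | intermediate
25 | (3S,3aS,5S,6S)-5-(2-hydroxypropan-2-yl)-3,8-dimethyl-1,2,3,3a,4,5,6,7-octahydroazulen-6-yl (2E)-3-(4-hydroxyphenyl)prop-2-enoate | CC1=C2CC[C@H](C)[C@@H]2C[C@H](C(C)(C)O)[C@@H](OC(=O)/C=C/c2ccc(O)cc2)C1 | target

## Step count and risks

Total step count: 13. Longest linear sequence: 12 steps (steps 1–5, then 7–13, from pent-3-yn-2-one); step 6 is a one-step branch.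

Steps most likely to fail:

**Step 7 (key step).** Three processes may interfere: migration of the silyl group from the enol oxygen to the cyclopropyl carbanion before transmetalation; slow transmetalation or protodemetalation of the hindered tertiary cyclopropylzinc; and, if the rearrangement is slowed because the new bond forms syn to the C3 methyl group, one-centre epimerisation of the cyclopropane. The fallback reverses the polarity so that no cyclopropyl carbanion is made. From 11, Miyaura borylation (B2pin2, PdCl2(PPh3)2, PPh3, KOPh, toluene, 50 °C) would give 4,4,5,5-tetramethyl-2-[(3S)-3-methylcyclopent-1-en-1-yl]-1,3,2-dioxaborolane F1. Suzuki–Miyaura coupling of F1 with iodide 7 as the electrophile (Pd(OAc)2, PCy3, CsF, dioxane, 90 °C; oxidative addition into iodocyclopropanes and the coupling proceed with retention) would again give 14. This rearranges at the coupling temperature, and the route is rejoined at 15.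

**Step 11.** Facial selectivity of the hydroboration may be poor, because the controlling centre C3a is two atoms from the alkene, and the tetrasubstituted alkene may be hydroborated in competition. The fallback puts C6 under catalyst control and C5 under thermodynamic control. From 18, copper-catalysed asymmetric conjugate borylation (CuCl, NaOt-Bu, whichever enantiomer of Tol-BINAP leads to the (6S)-boronate, B2pin2, MeOH, THF), followed by brief NaOMe equilibration of the ester-bearing centre to the trans isomer, would give methyl (3S,3aS,5S,6S)-3,8-dimethyl-6-(4,4,5,5-tetramethyl-1,3,2-dioxaborolan-2-yl)-1,2,3,3a,4,5,6,7-octahydroazulene-5-carboxylate F2. Oxidation (NaBO3·4H2O, THF/H2O) would give methyl (3S,3aS,5S,6S)-6-hydroxy-3,8-dimethyl-1,2,3,3a,4,5,6,7-octahydroazulene-5-carboxylate F3. Excess MeMgBr (THF, 0 °C) would convert F3 into 21, where the route is rejoined.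

**Step 12.** Acylation of the hindered secondary hydroxyl next to the tertiary carbinol may be slow, with competing acetyl transfer from the aryl acetate. The fallback builds the cinnamate by olefination instead. From 21, esterification with the small (diethoxyphosphoryl)acetic acid (DCC, DMAP, CH2Cl2) would give (3S,3aS,5S,6S)-5-(2-hydroxypropan-2-yl)-3,8-dimethyl-1,2,3,3a,4,5,6,7-octahydroazulen-6-yl 2-(diethoxyphosphoryl)acetate F4. Horner–Wadsworth–Emmons reaction of F4 with 4-acetoxybenzaldehyde (LiCl, i-Pr2NEt, MeCN, rt) would give the E-cinnamate 24, where the route is rejoined.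

Further compounds
F1 | step 7 | 4,4,5,5-tetramethyl-2-[(3S)-3-methylcyclopent-1-en-1-yl]-1,3,2-dioxaborolane | CC1(C)OB(OC1(C)C)C2=C[C@@H](C)CC2
F2 | step 11 | methyl (3S,3aS,5S,6S)-3,8-dimethyl-6-(4,4,5,5-tetramethyl-1,3,2-dioxaborolan-2-yl)-1,2,3,3a,4,5,6,7-octahydroazulene-5-carboxylate | CC1=C2CC[C@H](C)[C@@H]2C[C@H](C(=O)OC)[C@@H](B3OC(C)(C)C(C)(C)O3)C1
F3 | step 11 | methyl (3S,3aS,5S,6S)-6-hydroxy-3,8-dimethyl-1,2,3,3a,4,5,6,7-octahydroazulene-5-carboxylate | CC1=C2CC[C@H](C)[C@@H]2C[C@H](C(=O)OC)[C@@H](O)C1
F4 | step 12 | (3S,3aS,5S,6S)-5-(2-hydroxypropan-2-yl)-3,8-dimethyl-1,2,3,3a,4,5,6,7-octahydroazulen-6-yl 2-(diethoxyphosphoryl)acetate | CC1=C2CC[C@H](C)[C@@H]2C[C@H](C(C)(C)O)[C@@H](OC(=O)CP(=O)(OCC)OCC)C1
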